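The runs stem from a simulated flask on assumed constants; noise was put on by code.

A plateau tempts me to fit a constant and trust it, but spring's links stand at 32.2 % after 20.0 min, while its charge of second end groups, the limiting reagent by charge, allows 90.0 % of the first end groups charged. So this plateau cannot be read off the charges.

| flask | first end groups | second end groups | remark | time |
|---|---|---|---|---|
| spring | 0.050 M | 0.045 M | run made earlier |  |
| summer | 0.034 M | 0.045 M | run made earlier |  |
| dusk | 0.075 M | 0.045 M | run made earlier |  |
| midnight | 0.050 M | 0.068 M | run made earlier |  |
| maple | 0.050 M (fed, over 12 min) | 0.0450 M | all else is in the flask from the start; the feed brings no volume worth counting | 20 min |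
| elm | 0.050 M | 0.0450 M (fed, over 12 min) | all else is in the flask from the start; the feed brings no volume worth counting | 20 min |
| ash | 0.050 M | 0.0450 M | everything together at the start | 20 min |

| run | time / min | links / % |
|---|---|---|
| spring | 3.00 | 16.3 |
| spring | 6.00 | 24.2 |
| spring | 8.00 | 26.4 |
| spring | 12.0 | 29.4 |
| spring | 15.0 | 32.5 |
| spring | 20.0 | 32.2 |
| summer | 1.33 | 7.4 |
| summer | 2.00 | 11.4 |
| summer | 3.00 | 16.9 |
| summer | 5.00 | 25.0 |
| summer | 6.00 | 27.7 |
| summer | 10.0 | 32.2 |
| summer | 15.0 | 37.3 |
| dusk | 0.833 | 6.9 |
| dusk | 2.50 | 12.8 |
| dusk | 5.00 | 19.9 |
| dusk | 6.00 | 20.8 |
| dusk | 10.0 | 23.3 |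
| dusk | 12.0 | 23.7 |
| dusk | 15.0 | 23.3 |
| midnight | 1.33 | 13.5 |
| midnight | 2.50 | 22.4 |
| midnight | 5.00 | 31.3 |
| midnight | 8.00 | 37.4 |
| midnight | 15.0 | 42.0 |

(standard deviation of a reading: 1 percentage point)

- the flask that comes out highest in amount of links, in percent of the first end groups charged, or "all alike" when all lie within 1.5 percentage points (maple / elm / ash / all alike)
- links at the end, in percent of the first end groups charged, maple
- links at the end, in percent of the first end groups charged, elm
- links at the end, in percent of the first end groups charged, ash

- what was read earlier has a scatter of 1 percentage point, one standard deviation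

I start from spring's 35.8 %, which is the link yield, the links at the plateau per second end group charged. Ash has spring's recipe, so the yield puts ash at 32.2 % of the first end groups charged. Dusk is the test from another run: the yield predicts 21.5 % there and dusk reads 23.3 %.

The weak link is the constancy of the yield. Summer, with fewer first end groups, gives 28.2 %, less than spring's yield, so I let the yield go with [first end groups]. The feed in maple holds [first end groups] low, so I reforge maple with summer's yield and get 25.4 %. Elm receives its last second end groups at 12.0 min, which leaves 8.00 min, and spring at 8.00 min reads 26.4 %, so I commit to about that for elm. That leaves ash higher than both.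

The forecast also reads a plateau of about 37 % of the second end groups, “whatever the first-group charge”. It names ash highest at 33 %, with maple 29 % and elm 15 %, whereas I put maple and elm close together.

The flasks give ash highest at 32.1 %, with maple 21.9 % and elm 23.4 %.

    2 second end groups → self-condensation product (k = 0.0160 /M/s)
    first end groups + second end groups → links (k = 0.0310 /M/s)
    first end groups + second end groups → rings, rate k3*[first end groups] as long as [second end groups] is above zero (k = 5.60 × 10⁻⁴ /s)

At 20.0 min maple holds 0.00920 M of self-condensation product, more than the 0.00539 M in ash, and half of that turnover in maple is done by 3.08 min, while maple's rings stand at 30.1 % of the first end groups charged, less than the 35.8 % in ash. Maple's link yield ends at 24.3 %, below summer's. For the flask like maple but charged with 0.20 M of first end groups, spring's yield predicts 8.05 %, and that flask holds 7.51 % links at 20.0 min.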